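The ratio of free monomer to pre-initiator in the flask, n = 200 units per pre-initiator, is the loading, and the ledger below is built on it.

| flask | free monomer | pre-initiator | remark | time |
|---|---|---|---|---|
| Thursday's | 2.8 M | 10 mM | run made earlier |  |
| Friday's | 2 M | 20 mM | run made earlier |  |
| flask | 2.0 M | 10 mM |  | 8.0 min |

- Thursday's (time / min: monomer in chains / %, free monomer / %): 0.667: 3.9, 95.2; 1.33: 15.7, 84.6; 2.00: 27.3, 69.0; 3.00: 44.6, 55.5; 4.00: 54.4, 42.7; 5.00: 63.6, 36.9
- Friday's (time / min: monomer in chains / %, free monomer / %): 0.417: 3.0, 97.6; 0.667: 6.5, 94.1; 1.33: 22.9, 76.1; 2.50: 47.8, 49.8; 5.00: 68.3, 31.0

(each reading ± 1 percentage point)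

1. whether the average number of monomer units in a chain (chains begun, living or dead) reaches 300 by 8.0 min (no / yes)
2. average number of monomer units in a chain (chains begun, living or dead) at 8.0 min

- the average divides the monomer in chains by the number of chains begun, living and dead together
- the analysis behind the earlier runs scatters by 1 percentage point, standard deviation
- the earlier runs do not show the number of chains; that part of a forecast is a guess

First entry, pre-initiator: my own assumption is that each pre-initiator begins one chain. The earlier runs show no count of chains, so this entry is a guess.

Second entry, free monomer: with s the share of charged free monomer in chains, the average chain length is D = s·n. In Friday's run, with the same free monomer charge but twice the pre-initiator, the reading of s was 68.3% at 5.00 min, and I take that share as a rough figure for this flask at 8.0 min.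

Third entry, closing: my reckoning gives D near 137. With one chain per pre-initiator, reaching 300 in this flask would need s = 1.50, which is more than the whole charge, so my answer is no.

Fourth entry, the forecast: it differs, saying yes with 550, on the ground that “the runs show no clear initiator depletion”.

The flask gives 137 at 8.0 min, so the answer is no.

    free monomer + initiator → living end + monomer in chains (k = 0.0639 L mol⁻¹ s⁻¹)
    free monomer + living end → monomer in chains + living end, rate k2*[living end]*[free monomer] (k = 0.726 L mol⁻¹ s⁻¹)
    monomer in chains + living end → free monomer + living end, rate k3*[living end] as long as [monomer in chains] is above zero (k = 0.392 s⁻¹)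
    2 initiator → spent initiator (k = 1.10 L mol⁻¹ s⁻¹)
    2 free monomer → homo dimer (k = 1.94 × 10⁻⁵ L mol⁻¹ s⁻¹)
    pre-initiator → initiator (k = 0.0138 s⁻¹)

Pre-initiator stands at 0.13% of its charge at 8.00 min, with 0.00988 M of living end against 10 mM charged. The loading times the flask's 67.7% in chains gives 135. The neighbour charged with 1.2 M of free monomer has a loading of 120, and with its 50.8% in chains the same product gives 61.0, against its simulated 62.6.

The data stem from a simulated flask from invented constants, and the scatter is random.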